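The CH2 bridge is cut last: the target is isobutyrylfilicinic acid (used as its Mannich base) joined to C8 of 5,7-dihydroxy-6-isobutyryl-2,2-dimethyl-2H-chromene.
The strategy rests on the benzene ring of that chromene: in chromene numbering it bears oxygen on C5, C7 and C8a, the acyl group on C6 and its only free CH at C8. This is the pattern of a 4,6-dioxygenated 2-pyranone already fused to the dimethylpyran ring (giving C4a, C8a, C8, C7) plus an alkoxy ynone (giving C5, C6).
Key disconnection: C4a–C5 and C6–C7, by Diels–Alder addition of the silyloxy pyranopyranone to 1-ethoxy-4-methylpent-1-yn-3-one, then loss of CO2 from the bridged lactone.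
Ring order: pyranone ring (anhydride of 3-oxopentanedioic acid), then the 2H-pyran ring (Knoevenagel/oxa-6π with 3-methylbut-2-enal), then the benzene ring (key step, the pyranone ring is spent as CO2). The filicinic ring is made apart from phloroglucinol (acylation, gem-dimethylation).

Key step: step 5

Remark: the target has no stereocentre; its tri-carbonyl ring is taken in the enol tautomer of the given SMILES, the other keto/enol forms being the same compound.

Step 1
Reactants: 1 3-oxopentanedioic acid (1,3-acetonedicarboxylic acid)
Product: 2 4-hydroxy-2H-pyran-2,6(3H)-dione (enol form of 1,3-acetonedicarboxylic anhydride)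
Conditions: Ac2O, AcOH, 0–10 °C; filtration
Reagents that add atoms: none
Why: Cyclodehydration of the 1,5-diacid through its mixed acetic anhydride is a standard anhydride synthesis, and the enolised six-membered anhydride should crystallise from the cold medium before C-acetylation can compete.

Step 2
Reactants: 2 4-hydroxy-2H-pyran-2,6(3H)-dione; 3 3-methylbut-2-enal
Product: 5 2,2-dimethyl-2H,5H-pyrano[4,3-b]pyran-5,7(8H)-dione, via alkylidene trione 4 (not isolated)
Conditions: InCl3 (10 mol %), 4 Å MS, MeCN, 50 °C (3, 1.05 equiv)
Reagents that add atoms: none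
Why: Knoevenagel condensation of the strongly acidic cyclic β-dicarbonyl enol with the enal gives the 1-oxatriene 4, which should close by oxa-6π electrocyclisation through the ketone oxygen (formal [3+3] annulation, well known for cyclic 1,3-dicarbonyls such as 4-hydroxypyranones); an amine-free Lewis acid and sieves are chosen because amines or the water of condensation would open the anhydride.

Step 3
Reactants: 5 2,2-dimethyl-2H,5H-pyrano[4,3-b]pyran-5,7(8H)-dione
Product: 6 7-(tert-butyldimethylsilyloxy)-2,2-dimethyl-2H,5H-pyrano[4,3-b]pyran-5-one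
Conditions: TBSOTf, Et3N, CH2Cl2, −78 → 0 °C; pentane, filtration under Ar, used crude
Reagents that add atoms: tert-butyldimethylsilyl trifluoromethanesulfonate (TBSOTf), CC(C)(C)[Si](C)(C)OS(=O)(=O)C(F)(F)F
Why: Soft enolisation and O-silylation of the acidic C8 methylene next to the unconjugated anhydride carbonyl should give the silyl ketene acetal, driven by formation of the aromatic 2-pyranone ring, and the bulky TBS group with a non-aqueous work-up should keep this hydrolytically labile diene intact.

Step 4
Reactants: 7 ethoxyacetylene; 8 N-methoxy-N,2-dimethylpropanamide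
Product: 11 1-ethoxy-4-methylpent-1-yn-3-one, via lithium ethoxyacetylide 9 (not isolated), via lithium hemiaminal adduct 10 (not isolated)
Conditions: 7, n-BuLi, THF, −78 °C; then 8, −78 → 0 °C; aq NH4Cl
Reagents that add atoms: none
Why: Weinreb ketone synthesis, in which the lithium acetylide adds once to the N-methoxy-N-methylamide and the chelated tetrahedral adduct 10 releases the ynone only on the buffered quench, which avoids over-addition and acid-promoted hydration of the ynol ether.

Step 5
Reactants: 6 7-(tert-butyldimethylsilyloxy)-2,2-dimethyl-2H,5H-pyrano[4,3-b]pyran-5-one; 11 1-ethoxy-4-methylpent-1-yn-3-one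
Product: 13 1-[7-(tert-butyldimethylsilyloxy)-5-ethoxy-2,2-dimethyl-2H-chromen-6-yl]-2-methylpropan-1-one, via bridged lactone cycloadduct 12 (not isolated)
Conditions: PhMe, 80 °C, sealed tube, Ar (11, 1.5 equiv)
Reagents that add atoms: none
Why: Proposed new method: 6 is a cyclic 1,1,3-trioxygenated diene (C4a=C8a–C8=C7, pyranopyranone numbering) whose most nucleophilic terminus is the ring-fusion carbon C4a, so an asynchronous normal-demand [4+2] addition should join C4a to the electrophilic ethoxy-bearing β-carbon of the push-pull ynone 11 and the silyloxy-bearing C7 to its acyl-bearing α-carbon, and the bridged lactone 12 should then lose CO2 by retro-[4+2] at the reaction temperature. The closest known reaction types are the 2-pyranone/alkyne Diels–Alder reaction with CO2 extrusion and the Tamura cycloaddition of enolised homophthalic- and glutaconic-type anhydrides; a silyloxypyranone of this kind has not been combined with an alkoxy ynone. The benzene ring is closed by an intermolecular [4+2] cycloaddition that forms two C–C bonds (chromene C4a–C5 and C6–C7) and is then unmasked by cycloreversion, the pyranone ring being spent as CO2. No stereocentre is set, since the two bridgehead centres of 12 disappear on aromatisation. The step needs regioselectivity (acyl group between the two oxygens and para to the pyran oxygen) and chemoselectivity for the pyranone diene over the 2H-pyran diene C3=C4–C4a=C8a; the first is secured by the matched donor/acceptor polarisation of the two partners, the second by the silyl ketene acetal terminus, which makes the pyranone diene the more electron-rich one, and by the gem-dimethyl group that shields C3. A stepwise Michael/acylation/decarboxylation course starting at C8 would give the 5-hydroxy-7-ethoxy isomer with the same skeleton, which leads to the same diol 16 after dealkylation, and Lewis-acid-free heating below 90 °C is chosen so that the silyl ketene acetal and the ethyl ynol ether (retro-ene above about 100 °C) survive.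

Step 6
Reactants: 13 1-[7-(tert-butyldimethylsilyloxy)-5-ethoxy-2,2-dimethyl-2H-chromen-6-yl]-2-methylpropan-1-one
Product: 15 1-[7-(tert-butyldimethylsilyloxy)-5-hydroxy-2,2-dimethyl-2H-chromen-6-yl]-2-methylpropan-1-one, via aryloxydichloroborane 14 (not isolated)
Conditions: BCl3, CH2Cl2, −78 → −10 °C; then H2O
Reagents that add atoms: none
Why: Chelation-assisted ether cleavage, in which BCl3 should bind between the ketone oxygen and the flanking 5-ethoxy oxygen and chloride then removes the ethyl group by SN2, while the non-chelating pyran oxygen and the bulky silyl ether should be left alone; the step comes before desilylation so that no free phenol captures the boron or releases HCl onto the chromene alkene.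

Step 7
Reactants: 15 1-[7-(tert-butyldimethylsilyloxy)-5-hydroxy-2,2-dimethyl-2H-chromen-6-yl]-2-methylpropan-1-one
Product: 16 1-(5,7-dihydroxy-2,2-dimethyl-2H-chromen-6-yl)-2-methylpropan-1-one
Conditions: TBAF, AcOH, THF, 0 °C
Reagents that add atoms: none
Why: Fluoride-induced cleavage of the aryl silyl ether (Si–F bond formation) should be fast for a phenol ortho to a ketone, and the acetic acid buffer keeps the electron-rich product from standing as its oxidisable phenoxide.

Step 8
Reactants: 17 phloroglucinol (benzene-1,3,5-triol); 18 2-methylpropanoyl chloride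
Product: 19 2-methyl-1-(2,4,6-trihydroxyphenyl)propan-1-one (phlorisobutyrophenone)
Conditions: AlCl3, PhNO2, 65 °C; aq HCl
Reagents that add atoms: none
Why: Friedel–Crafts acylation of the threefold-symmetric, highly activated arene should stop at the mono-ketone because the aluminium-chelated product is deactivated.

Step 9
Reactants: 19 2-methyl-1-(2,4,6-trihydroxyphenyl)propan-1-one
Product: 21 3,5-dihydroxy-4,4-dimethyl-6-(2-methylpropanoyl)cyclohexa-2,5-dien-1-one (isobutyrylfilicinic acid), via mono-C-methyl ketone 20 (not isolated)
Conditions: NaOMe, MeI, MeOH, 0 °C → rt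
Reagents that add atoms: iodomethane, CI
Why: Dearomatising C-alkylation of the acylphloroglucinolate, in which the first C-methyl group raises the nucleophilicity of the same ring carbon so that the second methylation should give the gem-dimethyl cyclohexadienone, a known conversion of acylphloroglucinols into acylfilicinic acids.

Step 10
Reactants: 21 isobutyrylfilicinic acid
Product: 22 2-[(dimethylamino)methyl]-3,5-dihydroxy-4,4-dimethyl-6-(2-methylpropanoyl)cyclohexa-2,5-dien-1-one
Conditions: Me2N=CH2+ I−, Et3N, CH2Cl2, 0 °C → rt
Reagents that add atoms: N,N-dimethylmethyleneiminium iodide, C[N+](C)=C.[I-]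
Why: Mannich reaction, in which the enolate of the vinylogous acid attacks the preformed iminium ion at the only unsubstituted ring carbon, and the preformed salt avoids free formaldehyde, which would give the symmetric methylene-bis dimer.

Step 11
Reactants: 22 Mannich base of isobutyrylfilicinic acid; 16 1-(5,7-dihydroxy-2,2-dimethyl-2H-chromen-6-yl)-2-methylpropan-1-one
Product: 24 3,5-dihydroxy-2-{[5,7-dihydroxy-2,2-dimethyl-6-(2-methylpropanoyl)-2H-chromen-8-yl]methyl}-4,4-dimethyl-6-(2-methylpropanoyl)cyclohexa-2,5-dien-1-one (target), via methylene trione 23 (not isolated)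
Conditions: NaOAc (cat.), 1,4-dioxane, 80 °C (22, 1.5 equiv)
Reagents that add atoms: none
Why: Thermal β-elimination of dimethylamine from the Mannich base (retro-Michael) should give the electrophilic 2-methylene-1,3-dione 23, which the phloroglucinol-type phenol 16 traps by Michael addition through C8, its only free aromatic position, the usual way of assembling methylene-bridged acylphloroglucinol dimers.

Compound list
1 | 3-oxopentanedioic acid (1,3-acetonedicarboxylic acid) | OC(=O)CC(=O)CC(O)=O | starting material
2 | 4-hydroxy-2H-pyran-2,6(3H)-dione (1,3-acetonedicarboxylic anhydride, enol form) | OC1=CC(=O)OC(=O)C1 | intermediate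
3 | 3-methylbut-2-enal | CC(C)=CC=O | starting material
4 | 3-(3-methylbut-2-en-1-ylidene)-2H-pyran-2,4,6(3H,5H)-trione | CC(C)=CC=C1C(=O)CC(=O)OC1=O | intermediate
5 | 2,2-dimethyl-2H,5H-pyrano[4,3-b]pyran-5,7(8H)-dione | CC1(C)C=CC2=C(O1)CC(=O)OC2=O | intermediate
6 | 7-(tert-butyldimethylsilyloxy)-2,2-dimethyl-2H,5H-pyrano[4,3-b]pyran-5-one | CC1(C)C=CC2=C(O1)C=C(O[Si](C)(C)C(C)(C)C)OC2=O | intermediate
7 | ethoxyacetylene (ethoxyethyne) | CCOC#C | starting material
8 | N-methoxy-N,2-dimethylpropanamide | CC(C)C(=O)N(C)OC | starting material
9 | lithium ethoxyacetylide | [Li]C#COCC | intermediate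
10 | lithium 1-ethoxy-3-[methoxy(methyl)amino]-4-methylpent-1-yn-3-olate | CCOC#CC(O[Li])(C(C)C)N(C)OC | intermediate
11 | 1-ethoxy-4-methylpent-1-yn-3-one | CCOC#CC(=O)C(C)C | intermediate
12 | 2-oxabicyclo[2.2.2]octa-5,7-dien-3-one cycloadduct of 6 and 11 (lactone bridge between former C4a and C7 of 6; OTBS on the oxygen-bearing bridgehead; ethoxy and isobutyryl groups on the new alkene; dimethylpyran ring still fused) | CC1(C)C=CC23C(=O)OC(O[Si](C)(C)C(C)(C)C)(C=C2O1)C(C(=O)C(C)C)=C3OCC | intermediate
13 | 1-[7-(tert-butyldimethylsilyloxy)-5-ethoxy-2,2-dimethyl-2H-chromen-6-yl]-2-methylpropan-1-one | CCOc1c(C(=O)C(C)C)c(O[Si](C)(C)C(C)(C)C)cc2OC(C)(C)C=Cc12 | intermediate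
14 | dichloro{[7-(tert-butyldimethylsilyloxy)-2,2-dimethyl-6-(2-methylpropanoyl)-2H-chromen-5-yl]oxy}borane (ketone-chelated) | CC(C)C(=O)c1c(OB(Cl)Cl)c2C=CC(C)(C)Oc2cc1O[Si](C)(C)C(C)(C)C | intermediate
15 | 1-[7-(tert-butyldimethylsilyloxy)-5-hydroxy-2,2-dimethyl-2H-chromen-6-yl]-2-methylpropan-1-one | CC(C)C(=O)c1c(O)c2C=CC(C)(C)Oc2cc1O[Si](C)(C)C(C)(C)C | intermediate
16 | 1-(5,7-dihydroxy-2,2-dimethyl-2H-chromen-6-yl)-2-methylpropan-1-one | CC(C)C(=O)c1c(O)cc2OC(C)(C)C=Cc2c1O | intermediate
17 | phloroglucinol (benzene-1,3,5-triol) | Oc1cc(O)cc(O)c1 | starting material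
18 | 2-methylpropanoyl chloride (isobutyryl chloride) | CC(C)C(Cl)=O | starting material
19 | 2-methyl-1-(2,4,6-trihydroxyphenyl)propan-1-one | CC(C)C(=O)c1c(O)cc(O)cc1O | intermediate
20 | 2-methyl-1-(2,4,6-trihydroxy-3-methylphenyl)propan-1-one | CC(C)C(=O)c1c(O)cc(O)c(C)c1O | intermediate
21 | 3,5-dihydroxy-4,4-dimethyl-6-(2-methylpropanoyl)cyclohexa-2,5-dien-1-one (isobutyrylfilicinic acid) | CC(C)C(=O)C1=C(O)C(C)(C)C(O)=CC1=O | intermediate
22 | 2-[(dimethylamino)methyl]-3,5-dihydroxy-4,4-dimethyl-6-(2-methylpropanoyl)cyclohexa-2,5-dien-1-one | CC(C)C(=O)C1=C(O)C(C)(C)C(O)=C(CN(C)C)C1=O | intermediate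
23 | 5-hydroxy-4,4-dimethyl-2-methylidene-6-(2-methylpropanoyl)cyclohex-5-ene-1,3-dione | CC(C)C(=O)C1=C(O)C(C)(C)C(=O)C(=C)C1=O | intermediate
24 | 3,5-dihydroxy-2-{[5,7-dihydroxy-2,2-dimethyl-6-(2-methylpropanoyl)-2H-chromen-8-yl]methyl}-4,4-dimethyl-6-(2-methylpropanoyl)cyclohexa-2,5-dien-1-one | CC(C)C(=O)C1=C(O)C(C)(C)C(O)=C(Cc2c(O)c(C(=O)C(C)C)c(O)c3c2OC(C)(C)C=C3)C1=O | target

Total step count: 11. Longest linear sequence: 7 steps (steps 1, 2, 3, 5, 6, 7, 11).

Steps most likely to fail

Step 5 (Proposed new method). The silyl ketene acetal may be consumed by Mukaiyama–Michael addition without ring closure, by desilylation, by cycloaddition through the 2H-pyran diene (with loss of acetone instead of CO2), or by addition in the reversed orientation; the ynol ether may also fragment by retro-ene reaction before it cycloadds. The fallback uses known chemistry and leaves the route at 19 and 3: these are condensed under ethylenediammonium diacetate catalysis in refluxing toluene (or in pyridine at 110 °C). Knoevenagel condensation at an unsubstituted ring carbon of 19 should give the o-quinone methide 2-(3-methylbut-2-en-1-ylidene)-3,5-dihydroxy-4-(2-methylpropanoyl)cyclohexa-3,5-dien-1-one F1, and oxa-6π closure through the oxygen para to the ketone should give the chromene directly. The isomer from closure onto an ortho oxygen is removed by chromatography, and the route is rejoined at 16.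

Step 2. Ring opening or self-acylation of the anhydride, hydrolysis by the water of condensation, or a second condensation at C8 may outrun the annulation. The fallback sets out from 3 and purchased di-tert-butyl 3-oxopentanedioate, so that the same annulation is run on a stable diester under piperidinium acetate catalysis. The Knoevenagel product di-tert-butyl 2-(3-methylbut-2-en-1-ylidene)-3-oxopentanedioate F2 should close to tert-butyl 6-(2-tert-butoxy-2-oxoethyl)-2,2-dimethyl-2H-pyran-5-carboxylate F3. Both tert-butyl esters are then cleaved with CF3CO2H in CH2Cl2 at 0 °C to give 6-(carboxymethyl)-2,2-dimethyl-2H-pyran-5-carboxylic acid F4, and Ac2O at room temperature closes the anhydride, which rejoins the route at 5.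

Step 6. Ionisation of the tertiary allylic C2–O bond of the pyran or addition of HCl to the C3=C4 alkene may compete with the comparatively slow SN2 removal of an ethyl group, and early loss of the silyl group may lock the ketone in a boron chelate on the wrong side. The fallback carries the C5 oxygen as a methyl ether, which is cleaved under much milder chelation control, and sets out from 8 and 6. Lithium methoxyacetylide F5 (generated in situ from 2-chloro-1,1-dimethoxyethane and LiNEt2) is acylated with 8 through lithium 1-methoxy-3-[methoxy(methyl)amino]-4-methylpent-1-yn-3-olate F6 to give 1-methoxy-4-methylpent-1-yn-3-one F7. This is combined with 6 as in step 5 to give, through the bridged lactone cycloadduct F8, 1-[7-(tert-butyldimethylsilyloxy)-5-methoxy-2,2-dimethyl-2H-chromen-6-yl]-2-methylpropan-1-one F9. MgI2·OEt2 in toluene/Et2O then removes the chelated methyl group without a strong Lewis acid, and the route is rejoined at 15.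

Further compounds
F1 | step 5 | 2-(3-methylbut-2-en-1-ylidene)-3,5-dihydroxy-4-(2-methylpropanoyl)cyclohexa-3,5-dien-1-one (o-quinone methide) | CC(C)=CC=C1C(=O)C=C(O)C(C(=O)C(C)C)=C1O
F2 | step 2 | di-tert-butyl 2-(3-methylbut-2-en-1-ylidene)-3-oxopentanedioate | CC(C)=CC=C(C(=O)OC(C)(C)C)C(=O)CC(=O)OC(C)(C)C
F3 | step 2 | tert-butyl 6-(2-tert-butoxy-2-oxoethyl)-2,2-dimethyl-2H-pyran-5-carboxylate | CC(C)(C)OC(=O)CC1=C(C(=O)OC(C)(C)C)C=CC(C)(C)O1
F4 | step 2 | 6-(carboxymethyl)-2,2-dimethyl-2H-pyran-5-carboxylic acid | OC(=O)CC1=C(C(O)=O)C=CC(C)(C)O1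
F5 | step 6 | lithium methoxyacetylide | [Li]C#COC
F6 | step 6 | lithium 1-methoxy-3-[methoxy(methyl)amino]-4-methylpent-1-yn-3-olate | COC#CC(O[Li])(C(C)C)N(C)OC
F7 | step 6 | 1-methoxy-4-methylpent-1-yn-3-one | COC#CC(=O)C(C)C
F8 | step 6 | 2-oxabicyclo[2.2.2]octa-5,7-dien-3-one cycloadduct of 6 and F7 (methoxy analogue of 12) | CC1(C)C=CC23C(=O)OC(O[Si](C)(C)C(C)(C)C)(C=C2O1)C(C(=O)C(C)C)=C3OC
F9 | step 6 | 1-[7-(tert-butyldimethylsilyloxy)-5-methoxy-2,2-dimethyl-2H-chromen-6-yl]-2-methylpropan-1-one | COc1c(C(=O)C(C)C)c(O[Si](C)(C)C(C)(C)C)cc2OC(C)(C)C=Cc12
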